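**Strategy.** The C45 side chain is cut between the vinylic CH of the central trisubstituted olefin (fifth prenyl unit from the isopropylidene end) and the neighbouring CH2, which sits two carbons from the next C(CH3)=CH. That CH2–CH2–C(CH3)=CH motif is the footprint of a γ,δ-unsaturated acid. The key step is therefore a nickel-electrocatalytic decarboxylative alkenylation: the redox-active ester of a naphthyl-terminated C22 acid chain (carrying both 1,5-related methyl stereocentres and the quinone ring masked as its bis-methyl ether) loses CO2, and its primary radical is joined to a C24 (E)-alkenyl iodide with retention of olefin geometry. The precursor thus carries one carbon more than the product. Oxidative demethylation then unveils the naphthoquinone.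

Key step: step 19

Assumption: commercial (R)-(−)-citronellyl bromide 5 is taken as enantiomerically pure (it supplies two of the three stereocentres); material of lower purity would be upgraded before use.

**Aryl building block**

Step 1
Reactants: 1 menadione
Product: 3 1,4-dimethoxy-2-methylnaphthalene, via menadiol 2 (not isolated)
Conditions: Na2S2O4, Bu4NBr (cat.), THF/H2O, rt, N2; then aq NaOH, Me2SO4, rt
Reagents that add atoms: dimethyl sulfate COS(=O)(=O)OC
Why: Dithionite reduces the quinone to the hydroquinone, whose phenoxides are O-methylated in the same pot (reductive Williamson etherification).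

Step 2
Reactants: 3 1,4-dimethoxy-2-methylnaphthalene
Product: 4 2-(chloromethyl)-1,4-dimethoxy-3-methylnaphthalene
Conditions: (CH2O)n, conc. HCl, AcOH, 60 °C
Reagents that add atoms: formaldehyde C=O (as paraformaldehyde); hydrogen chloride Cl
Why: Blanc chloromethylation occurs at C3, the only free and most electron-rich position of the dimethoxy-substituted ring.

**Right-hand fragment (both 1,5-related methyl stereocentres)**

Step 3
Reactants: 5 (R)-citronellyl bromide
Product: 6 (2E,6R)-8-bromo-2,6-dimethyloct-2-en-1-ol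
Conditions: SeO2 (0.3 equiv), t-BuOOH (3 equiv), salicylic acid (cat.), CH2Cl2, rt
Reagents that add atoms: tert-butyl hydroperoxide CC(C)(C)OO; selenium dioxide O=[Se]=O (catalytic oxygen relay)
Why: Riley allylic oxidation (ene reaction, then [2,3]-sigmatropic shift) of the isopropylidene group is selective for the (E)-methyl group and leaves the primary bromide and the C6 stereocentre untouched.

Step 4
Reactants: 6 (2E,6R)-8-bromo-2,6-dimethyloct-2-en-1-ol
Product: 7 (2S,6R)-8-bromo-2,6-dimethyloctan-1-ol
Conditions: H2 (30 atm), Ru(OAc)2[(S)-BINAP] (0.5 mol%), MeOH, 25 °C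
Reagents that add atoms: none
Why: Noyori asymmetric hydrogenation of the allylic alcohol sets C2 under catalyst control; the (S)-BINAP ligand is expected to deliver H2 to the same olefin face, relative to the CH2OH anchor, as in the geraniol to (R)-citronellol reduction, which corresponds to 2S, and the remote 6R centre exerts no influence.

Step 5
Reactants: 7 (2S,6R)-8-bromo-2,6-dimethyloctan-1-ol; 8 1-(trimethylsilyl)propyne
Product: 10 (2S,6R)-2,6-dimethylundec-10-yn-1-ol, via silylated alkyne 9 (not isolated)
Conditions: 7 + n-BuLi (1 equiv), THF, −78 °C; added to LiCH2C≡CSiMe3 (from 8, n-BuLi, THF, −78 °C), DMPU, −78 °C → rt; then K2CO3, MeOH, rt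
Reagents that add atoms: none
Why: SN2 alkylation of the propargylic lithium reagent by the primary bromide (hydroxyl carried as its lithium alkoxide) is followed by protodesilylation of the alkynylsilane; no stereocentre is involved.

Step 6
Reactants: 10 (2S,6R)-2,6-dimethylundec-10-yn-1-ol; 4 2-(chloromethyl)-1,4-dimethoxy-3-methylnaphthalene
Product: 12 (2S,6R,10E)-12-(1,4-dimethoxy-3-methylnaphthalen-2-yl)-2,6,10-trimethyldodec-10-en-1-ol, via alkenylalane 11 (not isolated)
Conditions: Me3Al (3 equiv), Cp2ZrCl2 (0.25 equiv), ClCH2CH2Cl, 0 °C → rt; volatiles removed; then 4, NiCl2(PPh3)2 (5 mol%, reduced beforehand with n-BuLi to zerovalent nickel), THF, rt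
Reagents that add atoms: trimethylaluminium C[Al](C)C
Why: Negishi carboalumination adds CH3 and Al syn across the terminal alkyne with Al on the terminal carbon, which fixes the (E)-trisubstituted olefin, and the alkenylalane is then cross-coupled with the benzylic chloride under nickel catalysis with retention of geometry (hydroxyl carried as its aluminium alkoxide).

Step 7
Reactants: 12 (2S,6R,10E)-12-(1,4-dimethoxy-3-methylnaphthalen-2-yl)-2,6,10-trimethyldodec-10-en-1-ol
Product: 13 2-[(2E,7R,11S)-12-bromo-3,7,11-trimethyldodec-2-en-1-yl]-1,4-dimethoxy-3-methylnaphthalene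
Conditions: CBr4, PPh3, CH2Cl2, 0 °C
Reagents that add atoms: carbon tetrabromide BrC(Br)(Br)Br
Why: Appel reaction, SN2 displacement of the alkoxyphosphonium at the primary carbon, so the adjacent stereocentre is not touched.

**C7 acid synthon**

Step 8
Reactants: 14 (tert-butyldimethylsilyloxy)acetaldehyde; 15 isopropenylmagnesium bromide
Product: 16 1-[(tert-butyldimethylsilyl)oxy]-3-methylbut-3-en-2-ol (racemic)
Conditions: THF, −78 °C; cold aq NH4Cl quench
Reagents that add atoms: none
Why: 1,2-Addition of the alkenyl Grignard reagent to the aldehyde; the new carbinol centre is racemic, which is irrelevant because it is destroyed in step 9.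

Step 9
Reactants: 16 1-[(tert-butyldimethylsilyl)oxy]-3-methylbut-3-en-2-ol
Product: 17 methyl (4E)-6-[(tert-butyldimethylsilyl)oxy]-4-methylhex-4-enoate
Conditions: MeC(OMe)3 (5 equiv), EtCO2H (cat.), 110 °C, MeOH distilled off
Reagents that add atoms: trimethyl orthoacetate COC(C)(OC)OC
Why: Johnson–Claisen rearrangement through a chair transition state with the CH2OSi group equatorial gives the (E)-trisubstituted γ,δ-unsaturated ester.

Step 10
Reactants: 17 methyl (4E)-6-[(tert-butyldimethylsilyl)oxy]-4-methylhex-4-enoate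
Product: 18 methyl (4E)-6-bromo-4-methylhex-4-enoate
Conditions: Ph3PBr2, CH2Cl2, 0 °C → rt
Reagents that add atoms: triphenylphosphine dibromide BrP(Br)(c1ccccc1)(c1ccccc1)c1ccccc1
Why: Triphenylphosphine dibromide converts primary silyl ethers directly into bromides (silyl transfer to bromide, then SN2 collapse of the alkoxyphosphonium at the primary allylic carbon), so the (E)-olefin is retained.

Step 11
Reactants: 13 2-[(2E,7R,11S)-12-bromo-3,7,11-trimethyldodec-2-en-1-yl]-1,4-dimethoxy-3-methylnaphthalene; 18 methyl (4E)-6-bromo-4-methylhex-4-enoate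
Product: 20 methyl (4E,8S,12R,16E)-18-(1,4-dimethoxy-3-methylnaphthalen-2-yl)-4,8,12,16-tetramethyloctadeca-4,16-dienoate, via Grignard reagent 19 (not isolated)
Conditions: 13, Mg turnings, THF, 45 °C; then 18 (1.2 equiv), Li2CuCl4 (5 mol%), THF, −78 → −30 °C
Reagents that add atoms: none
Why: Copper-catalysed coupling of an alkyl Grignard reagent with a prenyl-type primary allylic bromide occurs at the α-carbon (the γ-carbon is fully substituted) with retention of the (E)-geometry, and at low temperature it outruns addition to the methyl ester.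

Step 12
Reactants: 20 methyl (4E,8S,12R,16E)-18-(1,4-dimethoxy-3-methylnaphthalen-2-yl)-4,8,12,16-tetramethyloctadeca-4,16-dienoate
Product: 21 (4E,8S,12R,16E)-18-(1,4-dimethoxy-3-methylnaphthalen-2-yl)-4,8,12,16-tetramethyloctadeca-4,16-dienoic acid
Conditions: LiOH·H2O, THF/MeOH/H2O, rt; then 1 M HCl to pH 3
Reagents that add atoms: lithium hydroxide [Li+].[OH-]
Why: Saponification of the methyl ester; no other group is base-sensitive.

**Left-hand fragment**

Step 13
Reactants: 22 geranyl bromide; 8 1-(trimethylsilyl)propyne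
Product: 23 trimethyl[(5E)-6,10-dimethylundeca-5,9-dien-1-yn-1-yl]silane
Conditions: 8, n-BuLi, THF, −78 °C; then 22, −78 → 0 °C
Reagents that add atoms: none
Why: SN2 alkylation of lithiated 1-(trimethylsilyl)propyne at the primary allylic bromide gives the 1,5-enyne with the (E)-olefin unchanged.

Step 14
Reactants: 23 trimethyl[(5E)-6,10-dimethylundeca-5,9-dien-1-yn-1-yl]silane
Product: 24 (2E,6E)-2,6-dimethyl-11-(trimethylsilyl)undeca-2,6-dien-10-yn-1-ol
Conditions: SeO2 (0.3 equiv), t-BuOOH (3 equiv), salicylic acid (cat.), CH2Cl2, 0 °C → rt, stopped at partial conversion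
Reagents that add atoms: tert-butyl hydroperoxide CC(C)(C)OO; selenium dioxide O=[Se]=O (catalytic oxygen relay)
Why: Riley oxidation attacks the more accessible terminal isopropylidene group at its (E)-methyl group in preference to the internal trisubstituted olefin; the regioisomers are separable by chromatography.

Step 15
Reactants: 24 (2E,6E)-2,6-dimethyl-11-(trimethylsilyl)undeca-2,6-dien-10-yn-1-ol
Product: 25 [(5E,9E)-11-bromo-6,10-dimethylundeca-5,9-dien-1-yn-1-yl]trimethylsilane
Conditions: CBr4, PPh3, CH2Cl2, −20 → 0 °C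
Reagents that add atoms: carbon tetrabromide BrC(Br)(Br)Br
Why: Appel reaction at the primary allylic carbon gives the allylic bromide without transposition or loss of (E)-geometry.

Step 16
Reactants: 5 (R)-citronellyl bromide; 25 [(5E,9E)-11-bromo-6,10-dimethylundeca-5,9-dien-1-yn-1-yl]trimethylsilane
Product: 27 trimethyl[(5E,9E,14S)-6,10,14,18-tetramethylnonadeca-5,9,17-trien-1-yn-1-yl]silane, via citronellylmagnesium bromide 26 (not isolated)
Conditions: 5, Mg turnings, THF, 40 °C; then 25, Li2CuCl4 (5 mol%), THF, −78 → 0 °C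
Reagents that add atoms: none
Why: Copper-catalysed α-selective allylic substitution by the alkyl Grignard reagent joins the two pieces with retention of olefin geometry; the citronellyl stereocentre is carried through unchanged (its descriptor becomes S by a priority change only).

Step 17
Reactants: 27 trimethyl[(5E,9E,14S)-6,10,14,18-tetramethylnonadeca-5,9,17-trien-1-yn-1-yl]silane
Product: 28 (5E,9E,14S)-6,10,14,18-tetramethylnonadeca-5,9,17-trien-1-yne
Conditions: K2CO3, MeOH/THF, rt
Reagents that add atoms: none
Why: Base-mediated protodesilylation of the alkynylsilane.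

Step 18
Reactants: 28 (5E,9E,14S)-6,10,14,18-tetramethylnonadeca-5,9,17-trien-1-yne
Product: 30 (1E,5E,9E,14S)-1-iodo-2,6,10,14,18-pentamethylnonadeca-1,5,9,17-tetraene, via alkenylalane 29 (not isolated)
Conditions: Me3Al (2.5 equiv), Cp2ZrCl2 (0.25 equiv), ClCH2CH2Cl, 0 °C → rt; then I2, THF, −30 → 0 °C
Reagents that add atoms: trimethylaluminium C[Al](C)C; iodine II
Why: Negishi carboalumination (syn addition of CH3–Al, Al terminal) followed by iodinolysis with retention gives the (E)-alkenyl iodide; the isolated trisubstituted olefins do not react.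

**Fragment union and end game**

Step 19
Reactants: 21 (4E,8S,12R,16E)-18-(1,4-dimethoxy-3-methylnaphthalen-2-yl)-4,8,12,16-tetramethyloctadeca-4,16-dienoic acid; 30 (1E,5E,9E,14S)-1-iodo-2,6,10,14,18-pentamethylnonadeca-1,5,9,17-tetraene
Product: 32 2-[(2E,7R,11S,14E,18E,22E,26E,31S)-3,7,11,15,19,23,27,31,35-nonamethylhexatriaconta-2,14,18,22,26,34-hexaen-1-yl]-1,4-dimethoxy-3-methylnaphthalene, via N-acyloxyphthalimide 31 (not isolated)
Conditions: 21, N-hydroxyphthalimide, DIC, DMAP (cat.), CH2Cl2, rt; filtered, solvent exchanged; then 30, NiCl2·6H2O (20 mol%), 2,2′-bipyridine (20 mol%), AgNO3 (0.3 equiv), DMF, Mg anode / reticulated vitreous carbon cathode, constant current, rt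
Reagents that add atoms: none
Why: The N-acyloxyphthalimide accepts an electron (from the cathode or from low-valent nickel) and fragments to phthalimide anion, CO2 and the primary homoallylic radical, while zerovalent nickel–bipyridine, regenerated at the silver-coated cathode against the sacrificial Mg anode, adds oxidatively to the C–I bond of 30 with retention to give an (E)-alkenyl complex of divalent nickel. Capture of the radical gives an alkyl(alkenyl) complex of trivalent nickel, and reductive elimination forms the C(sp3)–C(sp2) bond between the chain CH2 and the vinylic CH; the monovalent nickel left behind is reduced again at the cathode. The closest known reaction type is the nickel-electrocatalytic decarboxylative alkenylation of redox-active esters with alkenyl iodides, which has been applied to 1,5-diene terpenoid building blocks of this γ,δ-unsaturated acid / (E)-2-methylalkenyl iodide kind. No ring is closed and no stereocentre is formed; the three methyl stereocentres are remote from both reacting atoms. The step needs retention of the (E)-geometry of the alkenyl iodide, secured by stereoretentive oxidative addition and reductive elimination at nickel, and a radical that does not rearrange, secured because 3-exo closure of the homoallylic radical is slow and reversible compared with capture by nickel. Chemoselectivity rests on the substrate design: the quinone is masked as the non-reducible 1,4-dimethoxynaphthalene, and the isolated trisubstituted olefins are inert under the mildly reducing conditions.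

Step 20
Reactants: 32 2-[(2E,7R,11S,14E,18E,22E,26E,31S)-3,7,11,15,19,23,27,31,35-nonamethylhexatriaconta-2,14,18,22,26,34-hexaen-1-yl]-1,4-dimethoxy-3-methylnaphthalene
Product: 33 2-methyl-3-[(2E,7R,11S,14E,18E,22E,26E,31S)-3,7,11,15,19,23,27,31,35-nonamethylhexatriaconta-2,14,18,22,26,34-hexaen-1-yl]naphthalene-1,4-dione (target)
Conditions: (NH4)2Ce(NO3)6 (2.5 equiv), MeCN/H2O/CH2Cl2, 0 °C
Reagents that add atoms: water O
Why: Oxidative demethylation by tetravalent cerium (two one-electron oxidations, addition of water to the arene radical cation, loss of methanol) should give the 1,4-naphthoquinone, while the isolated trisubstituted olefins and the stereocentres are not affected at 0 °C.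

**Compound list**

1 | menadione (2-methylnaphthalene-1,4-dione) | CC1=CC(=O)c2ccccc2C1=O | starting material
2 | menadiol (2-methylnaphthalene-1,4-diol) | Cc1cc(O)c2ccccc2c1O | intermediate (not isolated)
3 | 1,4-dimethoxy-2-methylnaphthalene | COc1cc(C)c(OC)c2ccccc12 | intermediate
4 | 2-(chloromethyl)-1,4-dimethoxy-3-methylnaphthalene | ClCc1c(C)c(OC)c2ccccc2c1OC | intermediate
5 | (R)-citronellyl bromide, (6R)-8-bromo-2,6-dimethyloct-2-ene | CC(C)=CCC[C@@H](C)CCBr | starting material
6 | (2E,6R)-8-bromo-2,6-dimethyloct-2-en-1-ol | OC/C(C)=C/CC[C@@H](C)CCBr | intermediate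
7 | (2S,6R)-8-bromo-2,6-dimethyloctan-1-ol | OC[C@@H](C)CCC[C@@H](C)CCBr | intermediate
8 | 1-(trimethylsilyl)propyne | CC#C[Si](C)(C)C | starting material
9 | (2S,6R)-2,6-dimethyl-11-(trimethylsilyl)undec-10-yn-1-ol (lithium alkoxide in the flask) | OC[C@@H](C)CCC[C@@H](C)CCCC#C[Si](C)(C)C | intermediate (not isolated)
10 | (2S,6R)-2,6-dimethylundec-10-yn-1-ol | OC[C@@H](C)CCC[C@@H](C)CCCC#C | intermediate
11 | (E)-alkenyldimethylalane of 10, O-dimethylaluminium alkoxide | C[Al](C)OC[C@@H](C)CCC[C@@H](C)CCC/C(C)=C/[Al](C)C | intermediate (not isolated)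
12 | (2S,6R,10E)-12-(1,4-dimethoxy-3-methylnaphthalen-2-yl)-2,6,10-trimethyldodec-10-en-1-ol | OC[C@@H](C)CCC[C@@H](C)CCC/C(C)=C/Cc1c(C)c(OC)c2ccccc2c1OC | intermediate
13 | 2-[(2E,7R,11S)-12-bromo-3,7,11-trimethyldodec-2-en-1-yl]-1,4-dimethoxy-3-methylnaphthalene | BrC[C@@H](C)CCC[C@@H](C)CCC/C(C)=C/Cc1c(C)c(OC)c2ccccc2c1OC | intermediate
14 | (tert-butyldimethylsilyloxy)acetaldehyde | CC(C)(C)[Si](C)(C)OCC=O | starting material
15 | isopropenylmagnesium bromide | CC(=C)[Mg]Br | starting material
16 | 1-[(tert-butyldimethylsilyl)oxy]-3-methylbut-3-en-2-ol (racemic) | CC(=C)C(O)CO[Si](C)(C)C(C)(C)C | intermediate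
17 | methyl (4E)-6-[(tert-butyldimethylsilyl)oxy]-4-methylhex-4-enoate | COC(=O)CC/C(C)=C/CO[Si](C)(C)C(C)(C)C | intermediate
18 | methyl (4E)-6-bromo-4-methylhex-4-enoate | COC(=O)CC/C(C)=C/CBr | intermediate
19 | Grignard reagent of 13 | Br[Mg]C[C@@H](C)CCC[C@@H](C)CCC/C(C)=C/Cc1c(C)c(OC)c2ccccc2c1OC | intermediate (not isolated)
20 | methyl (4E,8S,12R,16E)-18-(1,4-dimethoxy-3-methylnaphthalen-2-yl)-4,8,12,16-tetramethyloctadeca-4,16-dienoate | COC(=O)CC/C(C)=C/CC[C@@H](C)CCC[C@@H](C)CCC/C(C)=C/Cc1c(C)c(OC)c2ccccc2c1OC | intermediate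
21 | (4E,8S,12R,16E)-18-(1,4-dimethoxy-3-methylnaphthalen-2-yl)-4,8,12,16-tetramethyloctadeca-4,16-dienoic acid | OC(=O)CC/C(C)=C/CC[C@@H](C)CCC[C@@H](C)CCC/C(C)=C/Cc1c(C)c(OC)c2ccccc2c1OC | intermediate
22 | geranyl bromide, (2E)-1-bromo-3,7-dimethylocta-2,6-diene | CC(C)=CCC/C(C)=C/CBr | starting material
23 | trimethyl[(5E)-6,10-dimethylundeca-5,9-dien-1-yn-1-yl]silane | CC(C)=CCC/C(C)=C/CCC#C[Si](C)(C)C | intermediate
24 | (2E,6E)-2,6-dimethyl-11-(trimethylsilyl)undeca-2,6-dien-10-yn-1-ol | OC/C(C)=C/CC/C(C)=C/CCC#C[Si](C)(C)C | intermediate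
25 | [(5E,9E)-11-bromo-6,10-dimethylundeca-5,9-dien-1-yn-1-yl]trimethylsilane | BrC/C(C)=C/CC/C(C)=C/CCC#C[Si](C)(C)C | intermediate
26 | (R)-citronellylmagnesium bromide | CC(C)=CCC[C@@H](C)CC[Mg]Br | intermediate (not isolated)
27 | trimethyl[(5E,9E,14S)-6,10,14,18-tetramethylnonadeca-5,9,17-trien-1-yn-1-yl]silane | CC(C)=CCC[C@@H](C)CCC/C(C)=C/CC/C(C)=C/CCC#C[Si](C)(C)C | intermediate
28 | (5E,9E,14S)-6,10,14,18-tetramethylnonadeca-5,9,17-trien-1-yne | CC(C)=CCC[C@@H](C)CCC/C(C)=C/CC/C(C)=C/CCC#C | intermediate
29 | (E)-alkenyldimethylalane of 28 | CC(C)=CCC[C@@H](C)CCC/C(C)=C/CC/C(C)=C/CC/C(C)=C/[Al](C)C | intermediate (not isolated)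
30 | (1E,5E,9E,14S)-1-iodo-2,6,10,14,18-pentamethylnonadeca-1,5,9,17-tetraene | CC(C)=CCC[C@@H](C)CCC/C(C)=C/CC/C(C)=C/CC/C(C)=C/I | intermediate
31 | 1,3-dioxoisoindolin-2-yl ester of acid 21 (N-acyloxyphthalimide) | O=C(CC/C(C)=C/CC[C@@H](C)CCC[C@@H](C)CCC/C(C)=C/Cc1c(C)c(OC)c2ccccc2c1OC)ON1C(=O)c2ccccc2C1=O | intermediate (not isolated)
32 | 2-[(2E,7R,11S,14E,18E,22E,26E,31S)-3,7,11,15,19,23,27,31,35-nonamethylhexatriaconta-2,14,18,22,26,34-hexaen-1-yl]-1,4-dimethoxy-3-methylnaphthalene | CC(C)=CCC[C@@H](C)CCC/C(C)=C/CC/C(C)=C/CC/C(C)=C/CC/C(C)=C/CC[C@@H](C)CCC[C@@H](C)CCC/C(C)=C/Cc1c(C)c(OC)c2ccccc2c1OC | intermediate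
33 | 2-methyl-3-[(2E,7R,11S,14E,18E,22E,26E,31S)-3,7,11,15,19,23,27,31,35-nonamethylhexatriaconta-2,14,18,22,26,34-hexaen-1-yl]naphthalene-1,4-dione | CC(C)=CCC[C@@H](C)CCC/C(C)=C/CC/C(C)=C/CC/C(C)=C/CC/C(C)=C/CC[C@@H](C)CCC[C@@H](C)CCC/C(C)=C/CC1=C(C)C(=O)c2ccccc2C1=O | target

**Totals**

Total step count: 20.
Longest linear sequence: 9 steps (steps 3, 4, 5, 6, 7, 11, 12, 19 and 20, from (R)-citronellyl bromide 5).

**Steps most likely to fail**

1. Step 19. The alkyl radical may be reduced or dimerise before nickel captures it, or the alkenyl iodide may be consumed by homocoupling or protodeiodination, so that cross-coupling of two valuable fragments used near 1:1 stays incomplete. Fallback, from acid 21 back to 32 by a polar cross-coupling: 21 would be esterified with N-hydroxypyridine-2-thione (DCC, DMAP, CH2Cl2, dark) to the thiohydroxamate ester 2-thioxopyridin-1(2H)-yl (4E,8S,12R,16E)-18-(1,4-dimethoxy-3-methylnaphthalen-2-yl)-4,8,12,16-tetramethyloctadeca-4,16-dienoate F1. Visible-light irradiation with CHI3 (Barton decarboxylative iodination) should give the homoallylic iodide 2-[(2E,7R,11S,14E)-17-iodo-3,7,11,15-tetramethylheptadeca-2,14-dien-1-yl]-1,4-dimethoxy-3-methylnaphthalene F2. Iodine–lithium exchange (t-BuLi, Et2O, −78 °C) and transmetalation with ZnBr2 give the corresponding alkylzinc bromide F3, which is coupled with alkenyl iodide 30 under Pd(PPh3)4 catalysis (Negishi coupling at zerovalent palladium, retention of olefin geometry) to rejoin the route at 32.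

2. Step 4. Hydrogen delivery to the 2-methyl allylic alcohol may show poor facial discrimination or the opposite sense, leaving a 1,5-diastereomer that cannot be separated. Fallback, from 6 back to 7 by biocatalysis instead of metal catalysis: 6 would be oxidised (MnO2, CH2Cl2) to (2E,6R)-8-bromo-2,6-dimethyloct-2-enal F4, which fermenting baker's yeast (ene-reductase followed by alcohol dehydrogenase, aqueous glucose, 30 °C) should reduce at the C=C bond with (S)-selectivity at the α-methyl carbon and then at the aldehyde, giving 7.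

3. Step 6. Carboalumination may be incomplete or regio-unselective in the presence of the aluminium alkoxide, and the benzylic chloride may undergo reductive homocoupling at nickel faster than transmetalation. Fallback, from 10 back to 12 with reversed polarity and isolated partners: carboalumination of 10 followed by iodinolysis (Me3Al, Cp2ZrCl2, ClCH2CH2Cl; then I2) should give (2S,6R,10E)-11-iodo-2,6,10-trimethylundec-10-en-1-ol F5. Chloride 4 is converted with zinc dust and LiCl in THF into [(1,4-dimethoxy-3-methylnaphthalen-2-yl)methyl]zinc chloride F6. Negishi coupling of F5 with excess F6 under Pd(PPh3)4 catalysis (the hydroxyl carried as its zinc alkoxide) returns to 12.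

**Further compounds**

F1 | step 19 | 2-thioxopyridin-1(2H)-yl (4E,8S,12R,16E)-18-(1,4-dimethoxy-3-methylnaphthalen-2-yl)-4,8,12,16-tetramethyloctadeca-4,16-dienoate | S=c1ccccn1OC(=O)CC/C(C)=C/CC[C@@H](C)CCC[C@@H](C)CCC/C(C)=C/Cc1c(C)c(OC)c2ccccc2c1OC
F2 | step 19 | 2-[(2E,7R,11S,14E)-17-iodo-3,7,11,15-tetramethylheptadeca-2,14-dien-1-yl]-1,4-dimethoxy-3-methylnaphthalene | ICC/C(C)=C/CC[C@@H](C)CCC[C@@H](C)CCC/C(C)=C/Cc1c(C)c(OC)c2ccccc2c1OC
F3 | step 19 | [(3E,7S,11R,15E)-17-(1,4-dimethoxy-3-methylnaphthalen-2-yl)-3,7,11,15-tetramethylheptadeca-3,15-dien-1-yl]zinc bromide | Br[Zn]CC/C(C)=C/CC[C@@H](C)CCC[C@@H](C)CCC/C(C)=C/Cc1c(C)c(OC)c2ccccc2c1OC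
F4 | step 4 | (2E,6R)-8-bromo-2,6-dimethyloct-2-enal | O=C/C(C)=C/CC[C@@H](C)CCBr
F5 | step 6 | (2S,6R,10E)-11-iodo-2,6,10-trimethylundec-10-en-1-ol | OC[C@@H](C)CCC[C@@H](C)CCC/C(C)=C/I
F6 | step 6 | [(1,4-dimethoxy-3-methylnaphthalen-2-yl)methyl]zinc chloride | Cl[Zn]Cc1c(C)c(OC)c2ccccc2c1OC
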